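**Retrosynthetic overview** (side chain numbered C1' = ketone carbon to C12' = ethyl terminus)
- Target ⇐ tert-butyl ester cleavage ⇐ C3-acylation (O→C acyl shift) of (R)-4-hydroxy-6-methyl-5,6-dihydropyran-2-one with the side-chain acid.
- Cross-conjugated diene ⇐ Suzuki coupling (C7'–C8') of an E-alkenylboronate with a Z-α-bromoenoate made from (S)-2-methylbutan-1-ol.
- Alkenylboronate ⇐ boryl-olefination of ethyl (R)-4-methyl-6-oxohexanoate.
- Key disconnection (C3'–C4'): this 1,6-dicarbonyl compound ⇐ zinc homoenolate of ethyl propanoate (nucleophilic β-carbon) + crotonaldehyde (electrophilic β-carbon); a chiral copper catalyst sets C4'.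
- Rings: only one, the δ-lactone, closed on its own (Claisen extension of methyl (R)-3-hydroxybutanoate, then acid lactonisation) before fragment union.

The sense of induction with Cu/Tol-BINAP in step 1, which must give (R)-5, is to be established on the first run (rotation against material of known configuration).

**Step 1**
Reactants: 1 (E)-but-2-enal (crotonaldehyde); 2 (1-ethoxycyclopropoxy)trimethylsilane
Product: 5 ethyl (R)-4-methyl-6-oxohexanoate, via zinc homoenolate 3 (not isolated), via silyl enol ether 4 (not isolated)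
Conditions: 2 (2.2 equiv), ZnCl2 (1.1 equiv), Et2O, 25 °C, 1 h; then Cu(O2CC4H3S) (copper thiophene-2-carboxylate, 5 mol %), enantiopure Tol-BINAP (6 mol %; the hand that delivers (R)-5), 1 (1.0 equiv), −30 → 0 °C; 1 M HCl, THF, 0 °C
Reagents that add atoms: none
Why: Proposed new method: homoenolate conjugate addition in which ZnCl2 opens 2 to the zinc homoenolate 3 and Me3SiCl, a Tol-BINAP-bound alkylcopper formed from 3 adds to the β-carbon of 1, and Me3SiCl traps the enolate as 4 so that 1,2-addition and aldol are suppressed, the bisphosphine selecting the enal face to set C4 of 5 as R; the closest known reactions are the racemic Cu-catalysed, Me3SiCl-promoted conjugate addition of 3 to enones and enals and the Cu/bisphosphine-catalysed enantioselective conjugate addition of dialkylzincs to enals.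

**Step 2**
Reactants: 5 ethyl (R)-4-methyl-6-oxohexanoate; 6 2-(dichloromethyl)-4,4,5,5-tetramethyl-1,3,2-dioxaborolane
Product: 7 ethyl (R,E)-4-methyl-7-(4,4,5,5-tetramethyl-1,3,2-dioxaborolan-2-yl)hept-6-enoate
Conditions: CrCl2 (8 equiv), lithium iodide (4 equiv), 6 (2 equiv), THF, 25 °C, 6 h
Reagents that add atoms: none
Why: Takai–Utimoto chromium-mediated boryl-olefination turns an aliphatic aldehyde into the E-alkenylboronate (typically E:Z > 20:1), is non-basic and leaves the ethyl ester and the C4 stereocentre untouched.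

**Step 3**
Reactants: 8 (S)-2-methylbutan-1-ol; 9 tert-butyl (triphenylphosphoranylidene)acetate
Product: 12 tert-butyl (S,Z)-2-bromo-4-methylhex-2-enoate, via (S)-2-methylbutanal 10 (not isolated), via bromo ylide 11 (not isolated)
Conditions: TEMPO (10 mol %), (diacetoxyiodo)benzene (1.1 equiv), CH2Cl2, 25 °C; then 11 (preformed from 9 and N-bromosuccinimide, CH2Cl2, −20 °C), 0 → 25 °C
Reagents that add atoms: N-bromosuccinimide, O=C1CCC(=O)N1Br
Why: TEMPO/(diacetoxyiodo)benzene oxidation gives the configurationally labile aldehyde 10 without over-oxidation, and it is consumed in the same flask by a Wittig reaction with the weakly basic stabilised bromo ylide 11, which places the ester trans to the sec-butyl group (Z-bromide) without epimerising the stereocentre carried over from 8.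

**Step 4**
Reactants: 7 ethyl (R,E)-4-methyl-7-(4,4,5,5-tetramethyl-1,3,2-dioxaborolan-2-yl)hept-6-enoate; 12 tert-butyl (S,Z)-2-bromo-4-methylhex-2-enoate
Product: 14 (4R,6E,8E,10S)-8-(tert-butoxycarbonyl)-4,10-dimethyldodeca-6,8-dienoic acid, via diester 13 (not isolated)
Conditions: Pd(dppf)Cl2 (5 mol %; dppf = 1,1'-bis(diphenylphosphino)ferrocene), LiOH·H2O (5 equiv), THF/H2O 4:1, 40 °C, 16 h; 1 M HCl to pH 3
Reagents that add atoms: lithium hydroxide, [Li+].[OH-]
Why: Suzuki–Miyaura coupling of the alkenylboronate with the α-bromoenoate proceeds with retention at both alkenes to give the 2-alkylidene-3-enoate 13, and the same aqueous LiOH then saponifies only the unhindered ethyl ester (the tert-butyl enoate is inert), with no stereocentre affected.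

**Step 5**
Reactants: 15 methyl (R)-3-hydroxybutanoate; 16 tert-butyl acetate
Product: 18 tert-butyl (R)-5-hydroxy-3-oxohexanoate, via lithium enolate of tert-butyl acetate 17 (not isolated)
Conditions: LiN(iPr)2 (3.3 equiv), 16 (3.3 equiv), THF, −78 °C; then 15, −78 → −30 °C; aq NH4Cl
Reagents that add atoms: none
Why: Crossed Claisen condensation in which excess enolate 17 first deprotonates the hydroxyl, then acylates at the methyl ester, the product being protected as its dianion; the stereocentre comes from the chiral pool and is not involved.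

**Step 6**
Reactants: 18 tert-butyl (R)-5-hydroxy-3-oxohexanoate
Product: 19 (R)-4-hydroxy-6-methyl-5,6-dihydro-2H-pyran-2-one
Conditions: CF3CO2H, CH2Cl2, 25 °C, 3 h
Reagents that add atoms: none
Why: Acid cleaves the tert-butyl ester and the δ-hydroxy β-keto acid lactonises to the six-membered enol lactone (the only ring of the target), leaving the stereocentre untouched.

**Step 7**
Reactants: 14 (4R,6E,8E,10S)-8-(tert-butoxycarbonyl)-4,10-dimethyldodeca-6,8-dienoic acid; 19 (R)-4-hydroxy-6-methyl-5,6-dihydro-2H-pyran-2-one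
Product: 21 tert-butyl (2E,3E,6R)-9-[(6R)-4-hydroxy-6-methyl-2-oxo-5,6-dihydro-2H-pyran-3-yl]-6-methyl-2-[(2S)-2-methylbutylidene]-9-oxonon-3-enoate, via O-acyl enol ester 20 (not isolated)
Conditions: DCC (1.2 equiv), DMAP (1.2 equiv), CH2Cl2, 0 → 25 °C, 16 h
Reagents that add atoms: none
Why: Carbodiimide esterification gives enol ester 20, which DMAP converts by a Fries-type O→C acyl migration into the chelated, thermodynamically favoured 3-acyl tricarbonyl, a known reaction type for 4-hydroxy-5,6-dihydropyran-2-ones that touches no stereocentre.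

**Step 8**
Reactants: 21 tert-butyl (2E,3E,6R)-9-[(6R)-4-hydroxy-6-methyl-2-oxo-5,6-dihydro-2H-pyran-3-yl]-6-methyl-2-[(2S)-2-methylbutylidene]-9-oxonon-3-enoate
Product: 22 (2E,3E,6R)-9-[(6R)-4-hydroxy-6-methyl-2-oxo-5,6-dihydro-2H-pyran-3-yl]-6-methyl-2-[(2S)-2-methylbutylidene]-9-oxonon-3-enoic acid (CNP0281879.1)
Conditions: CF3CO2H/CH2Cl2 1:4, 0 → 25 °C, 2 h
Reagents that add atoms: none
Why: Acidolysis of the tert-butyl ester (loss of isobutene) frees the dienoic acid without the basic hydrolysis that could open the acyl-lactone, and the stereocentres and alkene geometries are not affected.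

**Compound list**
1 | (E)-but-2-enal (crotonaldehyde) | C/C=C/C=O | starting material
2 | (1-ethoxycyclopropoxy)trimethylsilane | CCOC1(CC1)O[Si](C)(C)C | starting material
3 | bis(3-ethoxy-3-oxopropyl)zinc (zinc homoenolate of ethyl propanoate) | CCOC(=O)CC[Zn]CCC(=O)OCC | intermediate
4 | ethyl (4R)-4-methyl-6-(trimethylsilyloxy)hex-5-enoate (E/Z mixture at the enol ether) | CCOC(=O)CC[C@@H](C)C=CO[Si](C)(C)C | intermediate
5 | ethyl (R)-4-methyl-6-oxohexanoate | CCOC(=O)CC[C@@H](C)CC=O | intermediate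
6 | 2-(dichloromethyl)-4,4,5,5-tetramethyl-1,3,2-dioxaborolane | ClC(Cl)B1OC(C)(C)C(C)(C)O1 | starting material
7 | ethyl (R,E)-4-methyl-7-(4,4,5,5-tetramethyl-1,3,2-dioxaborolan-2-yl)hept-6-enoate | CCOC(=O)CC[C@@H](C)C/C=C/B1OC(C)(C)C(C)(C)O1 | intermediate
8 | (S)-2-methylbutan-1-ol | CC[C@H](C)CO | starting material
9 | tert-butyl (triphenylphosphoranylidene)acetate | CC(C)(C)OC(=O)C=P(c1ccccc1)(c1ccccc1)c1ccccc1 | starting material
10 | (S)-2-methylbutanal | CC[C@H](C)C=O | intermediate
11 | tert-butyl bromo(triphenylphosphoranylidene)acetate (bromo ylide) | CC(C)(C)OC(=O)C(Br)=P(c1ccccc1)(c1ccccc1)c1ccccc1 | intermediate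
12 | tert-butyl (S,Z)-2-bromo-4-methylhex-2-enoate | CC[C@H](C)/C=C(\Br)C(=O)OC(C)(C)C | intermediate
13 | ethyl (4R,6E,8E,10S)-8-(tert-butoxycarbonyl)-4,10-dimethyldodeca-6,8-dienoate | CC[C@H](C)/C=C(\C=C\C[C@H](C)CCC(=O)OCC)C(=O)OC(C)(C)C | intermediate
14 | (4R,6E,8E,10S)-8-(tert-butoxycarbonyl)-4,10-dimethyldodeca-6,8-dienoic acid | CC[C@H](C)/C=C(\C=C\C[C@H](C)CCC(=O)O)C(=O)OC(C)(C)C | intermediate
15 | methyl (R)-3-hydroxybutanoate | COC(=O)C[C@@H](C)O | starting material
16 | tert-butyl acetate | CC(=O)OC(C)(C)C | starting material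
17 | lithium enolate of tert-butyl acetate | [Li]OC(=C)OC(C)(C)C | intermediate
18 | tert-butyl (R)-5-hydroxy-3-oxohexanoate | C[C@@H](O)CC(=O)CC(=O)OC(C)(C)C | intermediate
19 | (R)-4-hydroxy-6-methyl-5,6-dihydro-2H-pyran-2-one | O=C1C=C(O)C[C@@H](C)O1 | intermediate
20 | (6R)-6-methyl-2-oxo-5,6-dihydro-2H-pyran-4-yl (4R,6E,8E,10S)-8-(tert-butoxycarbonyl)-4,10-dimethyldodeca-6,8-dienoate | CC[C@H](C)/C=C(\C=C\C[C@H](C)CCC(=O)OC1=CC(=O)O[C@H](C)C1)C(=O)OC(C)(C)C | intermediate
21 | tert-butyl (2E,3E,6R)-9-[(6R)-4-hydroxy-6-methyl-2-oxo-5,6-dihydro-2H-pyran-3-yl]-6-methyl-2-[(2S)-2-methylbutylidene]-9-oxonon-3-enoate | CC[C@H](C)/C=C(\C=C\C[C@H](C)CCC(=O)C1=C(O)C[C@@H](C)OC1=O)C(=O)OC(C)(C)C | intermediate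
22 | (2E,3E,6R)-9-[(6R)-4-hydroxy-6-methyl-2-oxo-5,6-dihydro-2H-pyran-3-yl]-6-methyl-2-[(2S)-2-methylbutylidene]-9-oxonon-3-enoic acid | CC[C@H](C)/C=C(\C=C\C[C@H](C)CCC(=O)C1=C(O)C[C@@H](C)OC1=O)C(=O)O | target

**Totals**
Total steps: 8. Longest linear sequence: 5 (steps 1, 2, 4, 7, 8).

**Steps most likely to fail, with fallbacks**

Step 1 (enantioselectivity and 1,4- versus 1,2-addition of an untested catalyst/nucleophile pair). The fallback sets out from 3 and comes back at 5, keeping the homoenolate bond construction but moving stereocontrol to an auxiliary. 3 is converted into its copper reagent with CuBr·SMe2 and added, with MgBr2·OEt2 chelating the two imide carbonyls, to (R)-3-[(E)-but-2-enoyl]-4-phenyloxazolidin-2-one F1, itself made in one operation from (R)-4-phenyloxazolidin-2-one and (E)-but-2-enoyl chloride. Attack anti to the phenyl group of the chelated s-cis imide gives ethyl (4R)-4-methyl-6-oxo-6-[(4R)-2-oxo-4-phenyloxazolidin-3-yl]hexanoate F2. LiSEt in THF at 0 °C then gives ethyl (R)-6-(ethylsulfanyl)-4-methyl-6-oxohexanoate F3 with recovery of the auxiliary, and Fukuyama reduction of F3 (Et3SiH, Pd/C, acetone) gives 5.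

Step 3 (Z:E ratio of the bromo-Wittig and loss of the volatile, epimerisable aldehyde). The fallback sets out from 10 (made in the flask from 8 as before) and 9 and comes back at 12, with bromine introduced after the olefination. Plain Wittig reaction of 10 with 9 gives tert-butyl (S,E)-4-methylhex-2-enoate F4. Addition of Br2 (CH2Cl2, 0 °C) gives tert-butyl (4S)-2,3-dibromo-4-methylhexanoate F5 as the anti-addition diastereomers, and Et3N-induced dehydrobromination through the ester enolate gives the thermodynamically preferred Z-bromide 12.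

Step 7 (incomplete O→C acyl migration or N-acylurea formation). The fallback sets out from 14 and 15 and comes back at 21, building the ring onto the acyl chain instead of acylating the ring. 14 is condensed with Meldrum's acid (DCC, DMAP, CH2Cl2) to tert-butyl (2E,3E,6R)-9-(2,2-dimethyl-4,6-dioxo-1,3-dioxan-5-ylidene)-9-hydroxy-6-methyl-2-[(2S)-2-methylbutylidene]non-3-enoate F6. Heating F6 with 15 in toluene at 90 °C (acylketene trapping) gives tert-butyl (2E,3E,6R)-11-{[(2R)-4-methoxy-4-oxobutan-2-yl]oxy}-6-methyl-2-[(2S)-2-methylbutylidene]-9,11-dioxoundec-3-enoate F7. Dieckmann cyclisation of F7 (KOtBu, THF, 0 °C) closes the lactone ring and gives 21.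

**Further compounds**
F1 | step 1 | (R)-3-[(E)-but-2-enoyl]-4-phenyloxazolidin-2-one | C/C=C/C(=O)N1[C@H](c2ccccc2)COC1=O
F2 | step 1 | ethyl (4R)-4-methyl-6-oxo-6-[(4R)-2-oxo-4-phenyloxazolidin-3-yl]hexanoate | CCOC(=O)CC[C@@H](C)CC(=O)N1[C@H](c2ccccc2)COC1=O
F3 | step 1 | ethyl (R)-6-(ethylsulfanyl)-4-methyl-6-oxohexanoate | CCOC(=O)CC[C@@H](C)CC(=O)SCC
F4 | step 3 | tert-butyl (S,E)-4-methylhex-2-enoate | CC[C@H](C)/C=C/C(=O)OC(C)(C)C
F5 | step 3 | tert-butyl (4S)-2,3-dibromo-4-methylhexanoate (anti-addition diastereomers) | CC[C@H](C)C(Br)C(Br)C(=O)OC(C)(C)C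
F6 | step 7 | tert-butyl (2E,3E,6R)-9-(2,2-dimethyl-4,6-dioxo-1,3-dioxan-5-ylidene)-9-hydroxy-6-methyl-2-[(2S)-2-methylbutylidene]non-3-enoate | CC[C@H](C)/C=C(\C=C\C[C@H](C)CCC(O)=C1C(=O)OC(C)(C)OC1=O)C(=O)OC(C)(C)C
F7 | step 7 | tert-butyl (2E,3E,6R)-11-{[(2R)-4-methoxy-4-oxobutan-2-yl]oxy}-6-methyl-2-[(2S)-2-methylbutylidene]-9,11-dioxoundec-3-enoate | CC[C@H](C)/C=C(\C=C\C[C@H](C)CCC(=O)CC(=O)O[C@H](C)CC(=O)OC)C(=O)OC(C)(C)C
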